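## Retrosynthetic overview

- The target is andrographolide with the 14‑OH removed (alkene moved into the lactone) and an equatorial 7‑OH added. Rings A and B, the lactone and five of the six stereocentres come intact from andrographolide, so no ring of the target is built.
- C7–OH is traced back to the 7‑ketone (axial hydride delivery sets 7R), and the ketone to the C7 methylene by a one‑flask allylic C–H to C=O oxidation. This C–O bond formation is the key step and is new.
- The butenolide (C13=C14, C12H2) is traced back to the 14‑hydroxy‑12(13)‑ene of andrographolide by reductive 1,3‑transposition through a C14–N bond (allylic diazene).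
- The 3,19‑diol is masked as its acetonide so that the Mitsunobu step sees one hydroxyl and the oxidation sees none. This temporary 1,3‑dioxane ring is closed first and opened in the last flask.

Assumption: andrographolide, the bulk diterpenoid lactone from Andrographis paniculata, is taken as the commercial starting material. Labdane numbering is used (C1–C20; lactone C13–C16, ring oxygen between C15 and C16).

## Route

Step 1
Reactants: 1 andrographolide
Product: 2 3,19-O-isopropylidene andrographolide
Conditions: 2,2-dimethoxypropane, pyridinium p-toluenesulfonate (cat.), toluene–DMSO, 80 °C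
Reagents that add atoms: 2,2-dimethoxypropane, COC(C)(C)OC
Why: Acid-catalysed acetonide formation (transacetalisation) closes a six-membered 1,3-dioxane across the 1,3-related 3-OH and 19-OH, the standard selective protection of andrographolide, so the allylic 14-OH stays the only free hydroxyl and no stereocentre is touched.

Step 2
Reactants: 2 3,19-O-isopropylidene andrographolide
Product: 5 3,19-O-isopropylidene-14-deoxyandrographolide, via N-sulfonylhydrazine adduct 3 (not isolated), via allylic diazene 4 (not isolated)
Conditions: PPh3, diethyl azodicarboxylate, 2-nitrobenzenesulfonylhydrazide (NBSH), N-methylmorpholine, −30 °C; then 23 °C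
Reagents that add atoms: none
Why: Myers reductive 1,3-transposition of an allylic alcohol: Mitsunobu displacement of the only free hydroxyl by the sulfonamide nitrogen of NBSH (SN2, inversion at C14, new C14–N bond), loss of 2-nitrobenzenesulfinic acid on warming, then retro-ene loss of N2 from the monoalkyl diazene delivers hydrogen to C12 and moves the alkene to C13=C14, which is the butenolide of the target; C12 and C14 end without stereochemistry, so nothing has to be controlled.

Step 3
Reactants: 5 3,19-O-isopropylidene-14-deoxyandrographolide
Product: 9 7-oxo-3,19-O-isopropylidene-14-deoxyandrographolide, via allylseleninic acid 6 (not isolated), via axial 7S-alcohol 7 (not isolated), via mesitylseleninate ester 8 (not isolated)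
Conditions: SeO2 (10 mol %), (2,4,6-Me3C6H2Se)2 (10 mol %), tBuOOH (4 equiv, anhydrous in decane), 4 Å molecular sieves, ClCH2CH2Cl, 23 °C then 60 °C
Reagents that add atoms: SeO2, O=[Se]=O (passes the oxygen to C7); tert-butyl hydroperoxide, CC(C)(C)OO (restores the oxygen on selenium at each turnover)
Why: Proposed new method: two selenium catalysts share one oxidant so that SeO2 performs the ene reaction at C17 (loss of the axial 7-H; the ring CH2 reacts before the C9 methine, and the electron-poor butenolide alkene is inert) and the [2,3]-sigmatropic shift that places oxygen on C7 on the face opposite the C10 methyl, and mesitylseleninic acid, made from the diselenide and tBuOOH, then esterifies this axial alcohol and the seleninate ester collapses by a five-membered syn-elimination that needs no overlap between the in-plane equatorial 7-H and the alkene (the reason SeO2/tBuOOH alone stops mainly at the alcohol), so both C7 epimers funnel to the exo-methylene ketone and no stereocentre has to be controlled; the closest known reactions are the SeO2/tBuOOH catalytic allylic hydroxylation (Riley-type) and the diaryl diselenide/tBuOOH oxidation of alcohols through areneseleninate esters, which have not been merged into a one-flask CH2-to-C=O oxidation that keeps an exocyclic alkene in place.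

Step 4
Reactants: 9 7-oxo-3,19-O-isopropylidene-14-deoxyandrographolide
Product: 11 (7R)-7-hydroxy-14-deoxyandrographolide, via 7R-hydroxy acetonide 10 (not isolated)
Conditions: NaBH4, CeCl3·7H2O, MeOH–THF (4:1), −78 °C; then AcOH–H2O (7:3), 23 °C
Reagents that add atoms: none
Why: Luche reduction: the cerium-activated ketone takes hydride 1,2 along the axial trajectory on the open face of ring B (the face of H5 and H9, opposite the axial C10 methyl), so the new hydroxyl ends equatorial and cis to that methyl, which is 7R, while the butenolide is left alone at −78 °C; aqueous acetic acid then hydrolyses the acetonide (acetal hydrolysis) in the same flask.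

## Compound list

1 | andrographolide; ent-labdane, (3R,4R,5S,9R,10S,14S), 12E, exocyclic 8(17)-methylene, 3-OH, 19-OH, 14-OH, 16,15-olide | C=C1CC[C@@H]2[C@](C)(CO)[C@H](O)CC[C@@]2(C)[C@@H]1C/C=C1/C(=O)OC[C@H]1O | starting material

2 | 3,19-O-isopropylidene andrographolide; 1,3-dioxane acetonide across O3 and O19, 14S-OH free, 12E, ring stereocentres as in 1 | C=C1CC[C@@H]2[C@]3(C)COC(C)(C)O[C@@H]3CC[C@@]2(C)[C@@H]1C/C=C1/C(=O)OC[C@H]1O | intermediate

3 | N-[(14R)-3,19-O-isopropylidene-14-deoxyandrographolid-14-yl]-N-(2-nitrobenzenesulfonyl)hydrazine; C14 inverted, 12E | C=C1CC[C@@H]2[C@]3(C)COC(C)(C)O[C@@H]3CC[C@@]2(C)[C@@H]1C/C=C1/C(=O)OC[C@@H]1N(N)S(=O)(=O)c1ccccc1[N+](=O)[O-] | intermediate (not isolated)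

4 | (14R)-14-diazenyl-3,19-O-isopropylidene-14-deoxyandrographolide; allylic monoalkyl diazene, 12E | C=C1CC[C@@H]2[C@]3(C)COC(C)(C)O[C@@H]3CC[C@@]2(C)[C@@H]1C/C=C1/C(=O)OC[C@@H]1N=N | intermediate (not isolated)

5 | 3,19-O-isopropylidene-14-deoxyandrographolide; 13(14)-en-16,15-olide, C12H2, ring stereocentres as in 1 | C=C1CC[C@@H]2[C@]3(C)COC(C)(C)O[C@@H]3CC[C@@]2(C)[C@@H]1CCC1=CCOC1=O | intermediate

6 | 3,19-O-isopropylidene-14-deoxyandrographol-7(8)-ene-17-seleninic acid; ene adduct, Se on C17, alkene moved to C7=C8 | O[Se](=O)CC1=CC[C@@H]2[C@]3(C)COC(C)(C)O[C@@H]3CC[C@@]2(C)[C@@H]1CCC1=CCOC1=O | intermediate (not isolated)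

7 | (7S)-7-hydroxy-3,19-O-isopropylidene-14-deoxyandrographolide; 7-OH axial, trans to the C10 methyl | C=C1[C@@H](O)C[C@@H]2[C@]3(C)COC(C)(C)O[C@@H]3CC[C@@]2(C)[C@@H]1CCC1=CCOC1=O | intermediate (not isolated)

8 | (7S)-7-O-(2,4,6-trimethylbenzeneseleninyl)-3,19-O-isopropylidene-14-deoxyandrographolide; seleninate ester of 7, mixture at selenium | C=C1[C@@H](O[Se](=O)c2c(C)cc(C)cc2C)C[C@@H]2[C@]3(C)COC(C)(C)O[C@@H]3CC[C@@]2(C)[C@@H]1CCC1=CCOC1=O | intermediate (not isolated)

9 | 7-oxo-3,19-O-isopropylidene-14-deoxyandrographolide; 8(17)-en-7-one | C=C1C(=O)C[C@@H]2[C@]3(C)COC(C)(C)O[C@@H]3CC[C@@]2(C)[C@@H]1CCC1=CCOC1=O | intermediate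

10 | (7R)-7-hydroxy-3,19-O-isopropylidene-14-deoxyandrographolide; 7-OH equatorial, cis to the C10 methyl | C=C1[C@H](O)C[C@@H]2[C@]3(C)COC(C)(C)O[C@@H]3CC[C@@]2(C)[C@@H]1CCC1=CCOC1=O | intermediate (not isolated)

11 | (7R)-7-hydroxy-14-deoxyandrographolide; (3R,4R,5S,7R,9S,10S), the C9 descriptor changes from 1 only because of the new oxygen at C7 | C=C1[C@H](O)C[C@@H]2[C@](C)(CO)[C@H](O)CC[C@@]2(C)[C@@H]1CCC1=CCOC1=O | target

## Step count and risks

Total steps: 4. Longest linear sequence: 4.

**Step 3 (the proposed new oxidation).** It may stall at alcohol 7 if seleninate formation is slow, lose the acetonide to the weakly acidic medium, or over-oxidise ketone 9 at C6. The fallback uses known chemistry and sets out from 5. SeO2 (cat.) and tBuOOH in CH2Cl2 at 23 °C, without the diselenide, give the axial alcohol 7, which is isolated. Dess–Martin periodinane with NaHCO3 in CH2Cl2 at 0 °C then gives ketone 9, where the route is rejoined. New compound on the way: none F0.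

**Step 2 (Mitsunobu/diazene transposition).** The hydrazide may attack C12 in SN2′ fashion, which after N2 loss gives the 12(13)-ene isomer, or the activated 14-OH may undergo 1,4-elimination to the 11,13-diene. The fallback sets out from 2. Ac2O, Et3N and 4-(dimethylamino)pyridine in CH2Cl2 give 14-O-acetyl-3,19-O-isopropylidene andrographolide F1. NaBH4 in MeOH–THF at −20 °C then adds hydride to C12 in conjugate fashion and the lactone enolate expels acetate (SN2′ reduction, as known for Baylis–Hillman acetates). This gives 5, where the route is rejoined.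

**Step 4 (reduction and deprotection).** Hydride may attack along the equatorial trajectory (giving the 7S epimer) or add 1,4, or the enone may isomerise to the 8(9)-en-7-one before reduction. The fallback replaces hydride delivery by SN2 inversion and sets out from 7, isolated as described for step 3. Mitsunobu esterification with 4-nitrobenzoic acid (PPh3, diisopropyl azodicarboxylate, toluene, 0 °C) gives, with inversion, (7R)-7-O-(4-nitrobenzoyl)-3,19-O-isopropylidene-14-deoxyandrographolide F2. K2CO3 in MeOH at 0 °C removes the ester and gives 10, where the route is rejoined. The AcOH–H2O stage of step 4 then gives 11.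

## Further compounds

F0 | step 3 | none | none
F1 | step 2 | 14-O-acetyl-3,19-O-isopropylidene andrographolide (14S, 12E) | C=C1CC[C@@H]2[C@]3(C)COC(C)(C)O[C@@H]3CC[C@@]2(C)[C@@H]1C/C=C1/C(=O)OC[C@H]1OC(C)=O
F2 | step 4 | (7R)-7-O-(4-nitrobenzoyl)-3,19-O-isopropylidene-14-deoxyandrographolide | C=C1[C@H](OC(=O)c2ccc(cc2)[N+](=O)[O-])C[C@@H]2[C@]3(C)COC(C)(C)O[C@@H]3CC[C@@]2(C)[C@@H]1CCC1=CCOC1=O
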